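**Plan**

- Locants used below: ring A = C1–C5 and C10; ring B = C5–C10 with C5=C6. C4 carries C19 (methyl) and C18 (CH2OAc), C8 carries C17, and C9 carries C20 and the chain C11–C15 (C16 on C13).
- Retrosynthesis: the acetate and acid are unveiled last. The C11–C12 bond is cut (olefination of a C11 aldehyde, then saturation). Then C7–C8 and C9–C10 are cut together. Then ring A is opened at C10=C5/C6=C7 (enyne metathesis) to an acyclic quaternary aldehyde, which comes from a 1,2-shift in an epoxy silyl ether.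
- Enabling feature: ring B is a cyclohexene whose C5=C6 bond lies between C7–C8 and C10–C9; C5 and C10 also belong to ring A; C9 is quaternary with a one-carbon arm (C11) that can be a formyl group. This is the retron of a [4+2] addition of an (E)-α-methyl enal to a 1-vinylcyclohexene.
- Forward order: C4 first (acyclic), then ring A with its diene, then ring B in one cycloaddition, then the chain.
- Stereochemistry: C4 comes from a Sharpless epoxidation and a stereospecific shift. C8/C9 come from the E geometry of the dienophile and C10 from the exo mode; their absolute sense comes from a chiral oxazaborolidinium catalyst matched with the C4 bias. C13 is bought in a chiral lactone.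

Key step: step 7

Remark: the 1,2-shift in step 4 is assumed to run anti (inversion at the migration terminus), as is usual for this rearrangement; the three purchased building blocks (an enyne, an enal, an enantiopure β-methyl lactone) are assumed available.

**Route**

Step 1
Reactants: 1 hept-1-en-6-yne
Product: 3 (2E)-3-methylocta-2,7-dien-1-ol, via (E)-alkenyldimethylalane 2 (not isolated)
Conditions: Me3Al (2 equiv), Cp2ZrCl2 (0.25 equiv), CH2Cl2, 0 °C → rt; then n-BuLi, THF, −78 °C; (CH2O)n, → rt; aq. HCl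
Reagents that add atoms: trimethylaluminium, C[Al](C)C; paraformaldehyde (as formaldehyde), C=O
Why: Negishi carboalumination adds CH3 and Al syn across the terminal alkyne with Al at the terminal carbon, and the derived alanate is hydroxymethylated with retention, so the E allylic alcohol should form while the isolated terminal alkene stays untouched.

Step 2
Reactants: 3 (2E)-3-methylocta-2,7-dien-1-ol
Product: 4 [(2S,3S)-3-methyl-3-(pent-4-en-1-yl)oxiran-2-yl]methanol
Conditions: Ti(OiPr)4 (10 mol%), diethyl L-(+)-tartrate (12 mol%), t-BuOOH, 4 Å molecular sieves, CH2Cl2, −20 °C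
Reagents that add atoms: tert-butyl hydroperoxide, CC(C)(C)OO
Why: Sharpless asymmetric epoxidation acts only on the allylic alkene, and with the L-(+)-tartrate ligand an (E)-3,3-disubstituted allylic alcohol of the geraniol type should give the (2S,3S)-epoxide.

Step 3
Reactants: 4 [(2S,3S)-3-methyl-3-(pent-4-en-1-yl)oxiran-2-yl]methanol
Product: 5 tert-butyl{[(2S,3S)-3-methyl-3-(pent-4-en-1-yl)oxiran-2-yl]methoxy}diphenylsilane
Conditions: t-BuPh2SiCl, imidazole, DMF, rt
Reagents that add atoms: tert-butyl(chloro)diphenylsilane, CC(C)(C)[Si](Cl)(c1ccccc1)c1ccccc1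
Why: Standard silylation of a primary alcohol; the bulky silyl group keeps the ether oxygen from binding the Lewis acid in step 4 and later serves as the large substituent on C4.

Step 4
Reactants: 5 tert-butyl{[(2S,3S)-3-methyl-3-(pent-4-en-1-yl)oxiran-2-yl]methoxy}diphenylsilane
Product: 6 (2S)-2-({[tert-butyl(diphenyl)silyl]oxy}methyl)-2-methylhept-6-enal
Conditions: MeAl(OAr)2 (Ar = 4-bromo-2,6-di-tert-butylphenyl; from Me3Al and 2 ArOH; 20 mol%), CH2Cl2, −78 → −20 °C
Reagents that add atoms: none
Why: Lewis-acid-promoted rearrangement of a 2,3-epoxy silyl ether to a β-siloxy aldehyde (semipinacol type): the bulky aluminium aryloxide opens the tertiary C–O bond and the siloxymethyl group shifts to that carbon anti to the leaving oxygen, so the epoxide configuration is relayed with inversion into the quaternary carbon (future C4).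

Step 5
Reactants: 6 (2S)-2-({[tert-butyl(diphenyl)silyl]oxy}methyl)-2-methylhept-6-enal
Product: 7 tert-butyl{[(2R)-2-ethynyl-2-methylhept-6-en-1-yl]oxy}diphenylsilane
Conditions: dimethyl (1-diazo-2-oxopropyl)phosphonate, K2CO3, MeOH, 0 °C → rt
Reagents that add atoms: dimethyl (1-diazo-2-oxopropyl)phosphonate (Ohira–Bestmann reagent), COP(=O)(OC)C(=[N+]=[N-])C(C)=O
Why: Ohira–Bestmann (Seyferth–Gilbert) homologation turns the aldehyde into the terminal alkyne; the aldehyde has no α-hydrogen, so the quaternary centre cannot epimerise and no β-elimination of the siloxy group is possible.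

Step 6
Reactants: 7 tert-butyl{[(2R)-2-ethynyl-2-methylhept-6-en-1-yl]oxy}diphenylsilane
Product: 8 tert-butyl{[(1R)-2-ethenyl-1-methylcyclohex-2-en-1-yl]methoxy}diphenylsilane
Conditions: second-generation Grubbs catalyst RuCl2(=CHPh)(PCy3)(H2IMes) (5 mol%), ethylene (1 atm), CH2Cl2, 40 °C
Reagents that add atoms: none
Why: Ring-closing enyne metathesis of the 1,7-enyne in the exo mode closes ring A (C10–C5 bond) and delivers the 1-vinylcyclohexene diene in one isomerisation; the quaternary carbon favours closure and ethylene keeps the ruthenium carbene turning over.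

Step 7
Reactants: 8 tert-butyl{[(1R)-2-ethenyl-1-methylcyclohex-2-en-1-yl]methoxy}diphenylsilane; 9 (2E)-2-methylbut-2-enal (tiglic aldehyde)
Product: 10 (1R,2S,5R,8aR)-5-({[tert-butyl(diphenyl)silyl]oxy}methyl)-1,2,5-trimethyl-1,2,3,5,6,7,8,8a-octahydronaphthalene-1-carbaldehyde
Conditions: 9 (3 equiv), (R)-tetrahydro-1-(2-methylphenyl)-3,3-diphenyl-1H,3H-pyrrolo[1,2-c][1,3,2]oxazaborole (20 mol%), HN(SO2CF3)2 (17 mol%), CH2Cl2, −78 → −40 °C
Reagents that add atoms: none
Why: The protonated oxazaborolidine binds the formyl oxygen of 9 (formyl C–H···O contact to the ring oxygen, enal s-trans and stacked on one phenyl group), and the activated enal adds to the s-cis diene C10=C5–C6=C7 of 8 in a concerted but asynchronous [4+2] cycloaddition in which the C7–C8 bond leads and the C9–C10 bond follows. The closest known reaction types are the Lewis-acid-promoted exo-selective Diels–Alder reaction of tiglic aldehyde with 6,6-disubstituted 1-vinylcyclohexenes (halimane and clerodane decalins) and the oxazaborolidinium-catalysed Diels–Alder reaction of 2-substituted enals. Ring B is closed as a six-membered carbocycle by intermolecular [4+2] cycloaddition, suprafacial on both partners, which leaves the new alkene at C5=C6. C8 and C9 take their relative configuration from the E geometry of 9 (C17 and C20 cis); C10 is set relative to C9 by the exo transition state that 2-substituted enals prefer (formyl group away from the diene, C20 over it, hence C20 trans to H10); the absolute sense of all three comes from the catalyst, whose (R) antipode should, by the pre-transition-state model, leave the Cα-Si face of 9 open. The step needs regioselectivity (C8 must bond to C7), secured by C7 being the unsubstituted, most nucleophilic and least hindered diene terminus; exo selectivity, secured by the α-methyl group of 9; and diene-face selectivity (addition anti to C18), enforced by the catalyst and supported by the large CH2OSi(t-Bu)Ph2 group, which should sit pseudoaxial on the half-chair of ring A and shield its own face. Diastereomers from minor pathways are expected to be separable at this aldehyde stage.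

Step 8
Reactants: 11 (4S)-4-methyloxolan-2-one [(S)-β-methyl-γ-butyrolactone]
Product: 12 [(2S)-3-carboxy-2-methylpropyl](triphenyl)phosphonium bromide
Conditions: Ph3P·HBr, neat, 160 °C
Reagents that add atoms: triphenylphosphine hydrobromide, [Br-].[PH+](c1ccccc1)(c1ccccc1)c1ccccc1
Why: Acid-assisted SN2 opening of a γ-butyrolactone at its O–CH2 carbon by bromide and then phosphine, a known route to (3-carboxypropyl)phosphonium salts; the stereocentre is not touched.

Step 9
Reactants: 10 (1R,2S,5R,8aR)-5-({[tert-butyl(diphenyl)silyl]oxy}methyl)-1,2,5-trimethyl-1,2,3,5,6,7,8,8a-octahydronaphthalene-1-carbaldehyde; 12 [(2S)-3-carboxy-2-methylpropyl](triphenyl)phosphonium bromide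
Product: 14 (3S,4Z)-5-[(1S,2S,5R,8aS)-5-({[tert-butyl(diphenyl)silyl]oxy}methyl)-1,2,5-trimethyl-1,2,3,5,6,7,8,8a-octahydronaphthalen-1-yl]-3-methylpent-4-enoic acid, via carboxylate ylide 13 (not isolated)
Conditions: 12 (3 equiv), NaN(SiMe3)2 (6 equiv), THF, 0 °C; then 10, rt → 50 °C; aq. HCl
Reagents that add atoms: none
Why: Wittig olefination with a non-stabilised carboxylate ylide joins C11 to C12; the aldehyde cannot enolise, the alkene geometry (Z expected) is irrelevant because it is saturated next, and C13 arrives unchanged from 11.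

Step 10
Reactants: 14 (3S,4Z)-5-[(1S,2S,5R,8aS)-5-({[tert-butyl(diphenyl)silyl]oxy}methyl)-1,2,5-trimethyl-1,2,3,5,6,7,8,8a-octahydronaphthalen-1-yl]-3-methylpent-4-enoic acid
Product: 15 (3R)-5-[(1R,2S,5R,8aS)-5-({[tert-butyl(diphenyl)silyl]oxy}methyl)-1,2,5-trimethyl-1,2,3,5,6,7,8,8a-octahydronaphthalen-1-yl]-3-methylpentanoic acid
Conditions: p-toluenesulfonyl hydrazide (10 equiv), NaOAc (12 equiv), THF/H2O, reflux
Reagents that add atoms: none
Why: Diimide reduction (concerted syn transfer of two hydrogens) is fast for the 1,2-disubstituted C11=C12 alkene and very slow for the trisubstituted ring alkene C5=C6 flanked by quaternary C4, so only the chain alkene should be saturated and no stereocentre is made or lost.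

Step 11
Reactants: 15 (3R)-5-[(1R,2S,5R,8aS)-5-({[tert-butyl(diphenyl)silyl]oxy}methyl)-1,2,5-trimethyl-1,2,3,5,6,7,8,8a-octahydronaphthalen-1-yl]-3-methylpentanoic acid
Product: 16 (3R)-5-[(1R,2S,5R,8aS)-5-(hydroxymethyl)-1,2,5-trimethyl-1,2,3,5,6,7,8,8a-octahydronaphthalen-1-yl]-3-methylpentanoic acid
Conditions: Bu4NF (4 equiv), THF, 50 °C; aq. NH4Cl
Reagents that add atoms: none
Why: Fluoride-mediated cleavage of the silyl ether under non-acidic conditions frees the C18 alcohol without risk of moving the C5=C6 double bond.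

Step 12
Reactants: 16 (3R)-5-[(1R,2S,5R,8aS)-5-(hydroxymethyl)-1,2,5-trimethyl-1,2,3,5,6,7,8,8a-octahydronaphthalen-1-yl]-3-methylpentanoic acid
Product: 18 (3R)-5-[(1R,2S,5R,8aS)-5-(acetoxymethyl)-1,2,5-trimethyl-1,2,3,5,6,7,8,8a-octahydronaphthalen-1-yl]-3-methylpentanoic acid, via mixed acetic anhydride 17 (not isolated)
Conditions: Ac2O (5 equiv), pyridine, 4-(dimethylamino)pyridine (cat.), CH2Cl2, rt; then H2O/THF, rt; dilute HCl wash
Reagents that add atoms: acetic anhydride, CC(=O)OC(C)=O
Why: Nucleophile-catalysed acetylation esterifies the neopentyl alcohol; the carboxylic acid is acylated only transiently as a mixed anhydride, which water cleaves back to the free acid on work-up.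

**Compound list**

1 | hept-1-en-6-yne | C=CCCCC#C | starting material
2 | dimethyl[(1E)-2-methylhepta-1,6-dien-1-yl]alane | C=CCCC/C(C)=C/[Al](C)C | intermediate
3 | (2E)-3-methylocta-2,7-dien-1-ol | C=CCCC/C(C)=C/CO | intermediate
4 | [(2S,3S)-3-methyl-3-(pent-4-en-1-yl)oxiran-2-yl]methanol | OC[C@@H]1O[C@@]1(C)CCCC=C | intermediate
5 | tert-butyl{[(2S,3S)-3-methyl-3-(pent-4-en-1-yl)oxiran-2-yl]methoxy}diphenylsilane | CC(C)(C)[Si](c1ccccc1)(c1ccccc1)OC[C@@H]1O[C@@]1(C)CCCC=C | intermediate
6 | (2S)-2-({[tert-butyl(diphenyl)silyl]oxy}methyl)-2-methylhept-6-enal | CC(C)(C)[Si](c1ccccc1)(c1ccccc1)OC[C@](C=O)(C)CCCC=C | intermediate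
7 | tert-butyl{[(2R)-2-ethynyl-2-methylhept-6-en-1-yl]oxy}diphenylsilane | CC(C)(C)[Si](c1ccccc1)(c1ccccc1)OC[C@](C#C)(C)CCCC=C | intermediate
8 | tert-butyl{[(1R)-2-ethenyl-1-methylcyclohex-2-en-1-yl]methoxy}diphenylsilane | CC(C)(C)[Si](c1ccccc1)(c1ccccc1)OC[C@]1(C)CCCC=C1C=C | intermediate
9 | (2E)-2-methylbut-2-enal (tiglic aldehyde) | C/C=C(\C)C=O | starting material
10 | (1R,2S,5R,8aR)-5-({[tert-butyl(diphenyl)silyl]oxy}methyl)-1,2,5-trimethyl-1,2,3,5,6,7,8,8a-octahydronaphthalene-1-carbaldehyde | CC(C)(C)[Si](c1ccccc1)(c1ccccc1)OC[C@]1(C)CCC[C@@H]2C1=CC[C@H](C)[C@@]2(C)C=O | intermediate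
11 | (4S)-4-methyloxolan-2-one | C[C@@H]1COC(=O)C1 | starting material
12 | [(2S)-3-carboxy-2-methylpropyl](triphenyl)phosphonium bromide | C[C@@H](CC(=O)O)C[P+](c1ccccc1)(c1ccccc1)c1ccccc1.[Br-] | intermediate
13 | sodium (3S)-3-methyl-4-(triphenyl-λ5-phosphanylidene)butanoate | [Na+].[O-]C(=O)C[C@H](C)C=P(c1ccccc1)(c1ccccc1)c1ccccc1 | intermediate
14 | (3S,4Z)-5-[(1S,2S,5R,8aS)-5-({[tert-butyl(diphenyl)silyl]oxy}methyl)-1,2,5-trimethyl-1,2,3,5,6,7,8,8a-octahydronaphthalen-1-yl]-3-methylpent-4-enoic acid | CC(C)(C)[Si](c1ccccc1)(c1ccccc1)OC[C@]1(C)CCC[C@@H]2C1=CC[C@H](C)[C@@]2(C)/C=C\[C@@H](C)CC(=O)O | intermediate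
15 | (3R)-5-[(1R,2S,5R,8aS)-5-({[tert-butyl(diphenyl)silyl]oxy}methyl)-1,2,5-trimethyl-1,2,3,5,6,7,8,8a-octahydronaphthalen-1-yl]-3-methylpentanoic acid | CC(C)(C)[Si](c1ccccc1)(c1ccccc1)OC[C@]1(C)CCC[C@@H]2C1=CC[C@H](C)[C@@]2(C)CC[C@@H](C)CC(=O)O | intermediate
16 | (3R)-5-[(1R,2S,5R,8aS)-5-(hydroxymethyl)-1,2,5-trimethyl-1,2,3,5,6,7,8,8a-octahydronaphthalen-1-yl]-3-methylpentanoic acid | OC[C@]1(C)CCC[C@@H]2C1=CC[C@H](C)[C@@]2(C)CC[C@@H](C)CC(=O)O | intermediate
17 | acetic (3R)-5-[(1R,2S,5R,8aS)-5-(acetoxymethyl)-1,2,5-trimethyl-1,2,3,5,6,7,8,8a-octahydronaphthalen-1-yl]-3-methylpentanoic anhydride | CC(=O)OC[C@]1(C)CCC[C@@H]2C1=CC[C@H](C)[C@@]2(C)CC[C@@H](C)CC(=O)OC(C)=O | intermediate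
18 | (3R)-5-[(1R,2S,5R,8aS)-5-(acetoxymethyl)-1,2,5-trimethyl-1,2,3,5,6,7,8,8a-octahydronaphthalen-1-yl]-3-methylpentanoic acid | CC(=O)OC[C@]1(C)CCC[C@@H]2C1=CC[C@H](C)[C@@]2(C)CC[C@@H](C)CC(=O)O | target

**Summary**

Total steps: 12. Longest linear sequence: 11 steps (steps 1–7 and 9–12); step 8 makes the side-chain salt separately.

Steps most likely to fail:

1. Step 7. The cycloaddition of a β-substituted enal with a hindered diene may be slow. Reagent control may work against, rather than with, the facial bias of C4. The acid catalyst may oligomerise the diene.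

2. Step 9. A β-branched, non-stabilised ylide may add too slowly to the neopentyl aldehyde, so that ylide decay outruns olefination. Fallback from 10 back to 15, using stabilised phosphonates and setting C13 by catalysis:
   - Horner–Wadsworth–Emmons reaction of 10 with dimethyl (2-oxopropyl)phosphonate and Ba(OH)2 in wet THF should give (3E)-4-[(1S,2S,5R,8aS)-5-({[tert-butyl(diphenyl)silyl]oxy}methyl)-1,2,5-trimethyl-1,2,3,5,6,7,8,8a-octahydronaphthalen-1-yl]but-3-en-2-one F1.
   - Conjugate reduction with [(Ph3P)CuH]6 gives the saturated methyl ketone 4-[(1R,2S,5R,8aS)-5-({[tert-butyl(diphenyl)silyl]oxy}methyl)-1,2,5-trimethyl-1,2,3,5,6,7,8,8a-octahydronaphthalen-1-yl]butan-2-one F2.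
   - A second Horner–Wadsworth–Emmons reaction (triethyl phosphonoacetate, NaH, THF) gives, after removal of the Z isomer, ethyl (2E)-5-[(1R,2S,5R,8aS)-5-({[tert-butyl(diphenyl)silyl]oxy}methyl)-1,2,5-trimethyl-1,2,3,5,6,7,8,8a-octahydronaphthalen-1-yl]-3-methylpent-2-enoate F3.
   - Copper hydride asymmetric conjugate reduction (CuCl, NaOtBu, (S)-p-tol-BINAP as the antipode proposed for 13R, polymethylhydrosiloxane) gives ethyl (3R)-5-[(1R,2S,5R,8aS)-5-({[tert-butyl(diphenyl)silyl]oxy}methyl)-1,2,5-trimethyl-1,2,3,5,6,7,8,8a-octahydronaphthalen-1-yl]-3-methylpentanoate F4.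
   - Saponification with LiOH in THF/H2O gives acid 15. This fallback also bypasses step 10.

3. Step 4. A hydride shift (to an α-siloxy ketone) or capture of the tertiary cation by the terminal alkene may compete with the siloxymethyl shift, and stereochemical fidelity is lost if the cation is long-lived. Fallback from 3 back to 7, making the quaternary centre by an SN2-type epoxide opening instead:
   - Sharpless epoxidation of 3 with diethyl D-(−)-tartrate gives the enantiomeric epoxide [(2R,3R)-3-methyl-3-(pent-4-en-1-yl)oxiran-2-yl]methanol F5.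
   - Et2AlC≡CSiMe3 (toluene, 0 °C) should open it at the tertiary carbon with inversion to give (2S,3R)-3-methyl-3-[(trimethylsilyl)ethynyl]oct-7-ene-1,2-diol F6.
   - NaIO4 cleaves the diol to (2R)-2-methyl-2-[(trimethylsilyl)ethynyl]hept-6-enal F7.
   - NaBH4 reduces it to (2R)-2-methyl-2-[(trimethylsilyl)ethynyl]hept-6-en-1-ol F8.
   - t-BuPh2SiCl and imidazole give tert-butyl({(2R)-2-methyl-2-[(trimethylsilyl)ethynyl]hept-6-en-1-yl}oxy)diphenylsilane F9.
   - K2CO3 in MeOH removes the alkynyl silyl group and gives alkyne 7.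

**Further compounds**

F1 | step 9 | (3E)-4-[(1S,2S,5R,8aS)-5-({[tert-butyl(diphenyl)silyl]oxy}methyl)-1,2,5-trimethyl-1,2,3,5,6,7,8,8a-octahydronaphthalen-1-yl]but-3-en-2-one | CC(C)(C)[Si](c1ccccc1)(c1ccccc1)OC[C@]1(C)CCC[C@@H]2C1=CC[C@H](C)[C@@]2(C)/C=C/C(C)=O
F2 | step 9 | 4-[(1R,2S,5R,8aS)-5-({[tert-butyl(diphenyl)silyl]oxy}methyl)-1,2,5-trimethyl-1,2,3,5,6,7,8,8a-octahydronaphthalen-1-yl]butan-2-one | CC(C)(C)[Si](c1ccccc1)(c1ccccc1)OC[C@]1(C)CCC[C@@H]2C1=CC[C@H](C)[C@@]2(C)CCC(C)=O
F3 | step 9 | ethyl (2E)-5-[(1R,2S,5R,8aS)-5-({[tert-butyl(diphenyl)silyl]oxy}methyl)-1,2,5-trimethyl-1,2,3,5,6,7,8,8a-octahydronaphthalen-1-yl]-3-methylpent-2-enoate | CC(C)(C)[Si](c1ccccc1)(c1ccccc1)OC[C@]1(C)CCC[C@@H]2C1=CC[C@H](C)[C@@]2(C)CC/C(C)=C/C(=O)OCC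
F4 | step 9 | ethyl (3R)-5-[(1R,2S,5R,8aS)-5-({[tert-butyl(diphenyl)silyl]oxy}methyl)-1,2,5-trimethyl-1,2,3,5,6,7,8,8a-octahydronaphthalen-1-yl]-3-methylpentanoate | CC(C)(C)[Si](c1ccccc1)(c1ccccc1)OC[C@]1(C)CCC[C@@H]2C1=CC[C@H](C)[C@@]2(C)CC[C@@H](C)CC(=O)OCC
F5 | step 4 | [(2R,3R)-3-methyl-3-(pent-4-en-1-yl)oxiran-2-yl]methanol | OC[C@H]1O[C@]1(C)CCCC=C
F6 | step 4 | (2S,3R)-3-methyl-3-[(trimethylsilyl)ethynyl]oct-7-ene-1,2-diol | OC[C@@H](O)[C@@](C)(C#C[Si](C)(C)C)CCCC=C
F7 | step 4 | (2R)-2-methyl-2-[(trimethylsilyl)ethynyl]hept-6-enal | O=C[C@@](C)(C#C[Si](C)(C)C)CCCC=C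
F8 | step 4 | (2R)-2-methyl-2-[(trimethylsilyl)ethynyl]hept-6-en-1-ol | OC[C@@](C)(C#C[Si](C)(C)C)CCCC=C
F9 | step 4 | tert-butyl({(2R)-2-methyl-2-[(trimethylsilyl)ethynyl]hept-6-en-1-yl}oxy)diphenylsilane | CC(C)(C)[Si](c1ccccc1)(c1ccccc1)OC[C@@](C)(C#C[Si](C)(C)C)CCCC=C
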